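The pyran ring of the 2H-chromene is cut at C2–C3 and C4–C4a, which leaves an aryl ether of a C(CH3)2 unit and a two-carbon piece. In one photoredox cascade a tertiary α-aryloxy radical, released from the N-acyloxyphthalimide of a fibrate-type acid, adds to phenyl vinyl sulfone (an acetylene equivalent) and the adduct radical closes onto C4a, the only free carbon ortho to O1 on the benzene ring (C8 carries OMe). The C5 hydroxyl beside C4a then expels sulfinate through an ortho-quinone methide and reveals the C3=C4 double bond. The precursor is an open-chain aryloxyisobutyrate built on a deoxybenzoin; the 1,2-diketone is made last.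

Key step: step 5

Remark on the chemistry: the target has no stereocentre and no stereogenic double bond, so it is one achiral compound and no stereocontrol is needed. Ring atoms are numbered as in the 2H-chromene (O1, C2, C3, C4, C4a, C5 to C8, C8a). Compounds 1, 2, 4 and 8 are taken as catalogue chemicals.

Step 1
Reactants: 1 4-methoxybenzene-1,3-diol; 2 2-(4-methoxyphenyl)acetic acid
Product: 3 1-(2,4-dihydroxy-5-methoxyphenyl)-2-(4-methoxyphenyl)ethan-1-one
Conditions: BF3·OEt2 (as solvent), 85 °C; aq. NaOAc work-up
Reagents that add atoms: none
Why: BF3-mediated Friedel–Crafts (Nencki-type) acylation should go at C6 of the resorcinol, the unhindered position ortho to one OH and para to the other, as in standard deoxybenzoin syntheses.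

Step 2
Reactants: 3 1-(2,4-dihydroxy-5-methoxyphenyl)-2-(4-methoxyphenyl)ethan-1-one; 4 tert-butyl 2-bromo-2-methylpropanoate
Product: 5 tert-butyl 2-{5-hydroxy-2-methoxy-4-[2-(4-methoxyphenyl)acetyl]phenoxy}-2-methylpropanoate
Conditions: K2CO3 (2 equiv), 4 (2 equiv), DMF, 70 °C
Reagents that add atoms: none
Why: Williamson etherification as in fibrate syntheses should take the free, more acidic 4-OH para to the ketone, because the 2-OH is tied up in a hydrogen bond to the carbonyl and carbonate does not enolise the ketone.

Step 3
Reactants: 5 tert-butyl 2-{5-hydroxy-2-methoxy-4-[2-(4-methoxyphenyl)acetyl]phenoxy}-2-methylpropanoate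
Product: 6 2-{5-hydroxy-2-methoxy-4-[2-(4-methoxyphenyl)acetyl]phenoxy}-2-methylpropanoic acid
Conditions: TFA/CH2Cl2 (1:2), rt
Reagents that add atoms: none
Why: Acidolysis of the tert-butyl ester (E1, loss of isobutene) should leave the tertiary aryl ether intact, since a cation α to the carboxyl group is not formed.

Step 4
Reactants: 6 2-{5-hydroxy-2-methoxy-4-[2-(4-methoxyphenyl)acetyl]phenoxy}-2-methylpropanoic acid
Product: 7 1,3-dioxoisoindolin-2-yl 2-{5-hydroxy-2-methoxy-4-[2-(4-methoxyphenyl)acetyl]phenoxy}-2-methylpropanoate
Conditions: N-hydroxyphthalimide (1.1 equiv), DIC (1.1 equiv), DMAP (10 mol %), CH2Cl2, rt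
Reagents that add atoms: N-hydroxyphthalimide, O=C1c2ccccc2C(=O)N1O
Why: Carbodiimide (Steglich-type) esterification should give the redox-active ester, because the hydrogen-bonded phenol is too poor a nucleophile to compete with N-hydroxyphthalimide for the hindered acyl group.

Step 5
Reactants: 7 1,3-dioxoisoindolin-2-yl 2-{5-hydroxy-2-methoxy-4-[2-(4-methoxyphenyl)acetyl]phenoxy}-2-methylpropanoate; 8 phenyl vinyl sulfone
Product: 11 1-(5-hydroxy-8-methoxy-2,2-dimethyl-2H-chromen-6-yl)-2-(4-methoxyphenyl)ethan-1-one, via 4-sulfonylchroman 9 (not isolated), via ortho-quinone methide 10 (not isolated)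
Conditions: fac-Ir(ppy)3 (1 mol %), 8 (1.5 equiv), degassed MeCN, 450 nm LEDs, rt; then DBU (3 equiv), 50 °C
Reagents that add atoms: none
Why: Excited fac-Ir(ppy)3 reduces the N-acyloxyphthalimide, which loses phthalimide anion and CO2; the nucleophilic tertiary α-aryloxy radical adds to the CH2 end of the electron-poor sulfone (bond C2–C3), the electrophilic α-sulfonyl radical attacks ring carbon C4a (bond C4–C4a), and Ir(IV) oxidises the cyclohexadienyl radical before phthalimide anion takes the proton, so the cascade is redox-neutral. The closest known reaction type is the photoredox (4+2) radical annulation of redox-active esters of aryloxy acids with electron-poor olefins to chromans, which rests on the decarboxylative Giese addition of fibrate-type radicals. The pyran ring closes in the six-membered ortho mode of homolytic aromatic substitution (6-endo with respect to the C4a–C8a bond), favoured by the gem-dimethyl group over 5-exo ipso attack, which has no productive exit for an ether. DBU then deprotonates the C5 phenol of 9, the phenoxide expels benzenesulfinate to give ortho-quinone methide 10, and removal of the γ-proton at C3 restores the arene and leaves the C3=C4 double bond, so the vinyl sulfone serves as an acetylene equivalent. No stereocentre remains, because C4 of 9 is formed as a racemate and becomes sp2. The step needs chemoselective polarity matching (nucleophilic radical to acceptor, electrophilic radical to the electron-rich arene, hence no telomerisation) and regioselective closure, which the substrate secures because the second position ortho to the ether oxygen carries OMe and C4a lies between two oxygen-bearing carbons.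

Step 6
Reactants: 11 1-(5-hydroxy-8-methoxy-2,2-dimethyl-2H-chromen-6-yl)-2-(4-methoxyphenyl)ethan-1-one
Product: 12 Dielsianone, 1-(5-hydroxy-8-methoxy-2,2-dimethyl-2H-chromen-6-yl)-2-(4-methoxyphenyl)ethane-1,2-dione
Conditions: SeO2 (1.5 equiv), 1,4-dioxane/H2O (20:1), 90 °C
Reagents that add atoms: selenium dioxide, O=[Se]=O
Why: Riley oxidation of the doubly activated ArC(=O)CH2Ar methylene should give the 1,2-diketone, and the ring alkene should be spared because the chromene has no allylic C–H (C2 is quaternary).

Compound list
1 | 4-methoxybenzene-1,3-diol (4-methoxyresorcinol) | COc1ccc(O)cc1O | starting material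
2 | 2-(4-methoxyphenyl)acetic acid | COc1ccc(CC(=O)O)cc1 | starting material
3 | 1-(2,4-dihydroxy-5-methoxyphenyl)-2-(4-methoxyphenyl)ethan-1-one | COc1ccc(CC(=O)c2cc(OC)c(O)cc2O)cc1 | intermediate
4 | tert-butyl 2-bromo-2-methylpropanoate | CC(C)(Br)C(=O)OC(C)(C)C | starting material
5 | tert-butyl 2-{5-hydroxy-2-methoxy-4-[2-(4-methoxyphenyl)acetyl]phenoxy}-2-methylpropanoate | COc1ccc(CC(=O)c2cc(OC)c(OC(C)(C)C(=O)OC(C)(C)C)cc2O)cc1 | intermediate
6 | 2-{5-hydroxy-2-methoxy-4-[2-(4-methoxyphenyl)acetyl]phenoxy}-2-methylpropanoic acid | COc1ccc(CC(=O)c2cc(OC)c(OC(C)(C)C(=O)O)cc2O)cc1 | intermediate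
7 | 1,3-dioxoisoindolin-2-yl 2-{5-hydroxy-2-methoxy-4-[2-(4-methoxyphenyl)acetyl]phenoxy}-2-methylpropanoate | COc1ccc(CC(=O)c2cc(OC)c(OC(C)(C)C(=O)ON3C(=O)c4ccccc4C3=O)cc2O)cc1 | intermediate
8 | phenyl vinyl sulfone (ethenylsulfonylbenzene) | C=CS(=O)(=O)c1ccccc1 | starting material
9 | rac-1-[5-hydroxy-8-methoxy-2,2-dimethyl-4-(phenylsulfonyl)chroman-6-yl]-2-(4-methoxyphenyl)ethan-1-one (racemic, not isolated) | COc1ccc(CC(=O)c2cc(OC)c3c(c2O)C(S(=O)(=O)c2ccccc2)CC(C)(C)O3)cc1 | intermediate
10 | 8-methoxy-6-[2-(4-methoxyphenyl)acetyl]-2,2-dimethyl-2,3-dihydro-5H-chromen-5-one (ortho-quinone methide with C4=C4a, C6=C7 and C8=C8a double bonds, not isolated) | COc1ccc(CC(=O)C2=CC(OC)=C3OC(C)(C)CC=C3C2=O)cc1 | intermediate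
11 | 1-(5-hydroxy-8-methoxy-2,2-dimethyl-2H-chromen-6-yl)-2-(4-methoxyphenyl)ethan-1-one | COc1ccc(CC(=O)c2cc(OC)c3c(c2O)C=CC(C)(C)O3)cc1 | intermediate
12 | Dielsianone, 1-(5-hydroxy-8-methoxy-2,2-dimethyl-2H-chromen-6-yl)-2-(4-methoxyphenyl)ethane-1,2-dione | COc1ccc(C(=O)C(=O)c2cc(OC)c3c(c2O)C=CC(C)(C)O3)cc1 | target

Total step count: 6
Longest linear sequence: 6 steps (1 to 3 to 5 to 6 to 7 to 11 to 12)

Steps most likely to fail

1. Step 5. The α-sulfonyl adduct radical may be reduced or take up a hydrogen atom before it closes onto the arene, so that open-chain material forms instead of the ring. The later expulsion of sulfinate may also stay incomplete. The fallback sets out from 3 and comes back to the route at 11. Compound 3 would be alkylated at the free 4-OH with 3-chloro-3-methylbut-1-yne (K2CO3, KI, cat. CuCl, acetone, reflux) to give the aryl 1,1-dimethylpropargyl ether 1-{2-hydroxy-5-methoxy-4-[(2-methylbut-3-yn-2-yl)oxy]phenyl}-2-(4-methoxyphenyl)ethan-1-one F1. Heating F1 in N,N-diethylaniline at about 180 °C should then bring about the aromatic propargyl Claisen rearrangement to the only free ortho carbon, followed by a 1,5-hydrogen shift and oxa-6π electrocyclisation to 11. This fallback gives up the formation of both ring C–C bonds in one operation and replaces steps 2 to 5.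

2. Step 6. Electrophilic selenium(IV) may attack the electron-rich ring alkene, or the hot, weakly acidic medium may hydrate or oligomerise the chromene while the methylene is oxidised. The fallback sets out from 9 and comes back to the route at 12. The irradiation of step 5 would be worked up before DBU is added, so that 9 is isolated with the alkene still masked as the sulfone. SeO2 in dioxane/water at 90 °C should then oxidise the methylene to give rac-1-[5-hydroxy-8-methoxy-2,2-dimethyl-4-(phenylsulfonyl)chroman-6-yl]-2-(4-methoxyphenyl)ethane-1,2-dione F2. Treatment of F2 with DBU in MeCN at 50 °C should expel sulfinate through the ortho-quinone methide and give 12, so the alkene never meets the oxidant.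

3. Step 2. The tertiary bromide may lose HBr faster than the hindered, weakly nucleophilic para-acyl phenoxide substitutes it, and the methacrylate so formed may then add the phenoxide at the wrong carbon. The fallback sets out from 3 and comes back to the route at 6. A Bargellini reaction of 3 with 1,1,1-trichloro-2-methylpropan-2-ol and powdered NaOH in acetone (0 °C to rt, then acidification) should let the phenoxide open the gem-dichloro epoxide formed in the flask at its tertiary carbon, and hydrolysis of the acyl chloride gives acid 6 directly. This makes no new compound, F0, and also replaces step 3.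

Further compounds
F1 | step 5 | 1-{2-hydroxy-5-methoxy-4-[(2-methylbut-3-yn-2-yl)oxy]phenyl}-2-(4-methoxyphenyl)ethan-1-one | COc1ccc(CC(=O)c2cc(OC)c(OC(C)(C)C#C)cc2O)cc1
F2 | step 6 | rac-1-[5-hydroxy-8-methoxy-2,2-dimethyl-4-(phenylsulfonyl)chroman-6-yl]-2-(4-methoxyphenyl)ethane-1,2-dione | COc1ccc(C(=O)C(=O)c2cc(OC)c3c(c2O)C(S(=O)(=O)c2ccccc2)CC(C)(C)O3)cc1
F0 | step 2 | none | none
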